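The ratio to carry here is loss of target over gain of target. If partner multiplies both steps alike, the pace follows partner while that ratio stays put, and the ratio then gives the peak of target as a share of the starting material charged.

| flask | starting material | partner | target | time |
|---|---|---|---|---|
| dawn | 0.800 M | 0.640 M |  |  |
| autumn | 0.800 M | 0.640 M | 0.240 M |  |
| dusk | 0.400 M | 0.640 M |  |  |
| midnight | 0.800 M | 1.30 M |  |  |
| spring | 0.400 M | 0.210 M |  | 53 min |

- dawn run (time / min: [target] / M): 8.8: 0.139; 18: 0.221; 26: 0.265; 35: 0.290; 44: 0.312; 53: 0.331
- autumn run (time / min: [target] / M): 8.8: 0.358; 18: 0.419; 26: 0.442; 35: 0.465; 44: 0.480; 53: 0.477
- dusk run (time / min: [target] / M): 8.8: 0.074; 18: 0.121; 26: 0.145; 35: 0.164; 44: 0.180; 53: 0.191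
- midnight run (time / min: [target] / M): 8.8: 0.270; 18: 0.362; 26: 0.395; 35: 0.403; 44: 0.400; 53: 0.396

(standard deviation of a reading: 0.004 M)

- Overall: starting material + partner -> target.
- Constant volume, constant temperature.
- "The second partner" is partner.
- An order is taken over about fifteen percent of the charge, up and down.

- the power of [starting material] that the first rate follows, about the charge of the dawn run; measure it at two percent of starting material made into target (one fixed amount of target, the same in the runs compared)
- the power of [partner] that the first rate follows, about the charge of the dawn run; measure it at two percent of starting material made into target
- target in the spring run at 53 min, as a share of the starting material charged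
- which of these the readings show (the substrate pairs with itself / the product reacts on with the second partner / the product decays / the product binds the second partner / the product speeds the reaction)

Dawn against autumn gives the ratio. In the first 8.8 min, the dawn run gains 17.4% of its charge. The autumn run, which starts with target at 30.0% of its starting material, gains 14.7%, less than dawn, a shortfall of 15.1%. Shortfall over target share reads the loss ratio at 0.504, the selectivity factor: the rate at which target is lost over the rate at which it forms, at equal shares of target and starting material and at the partner charge of dawn and autumn.

The objection is that starting material has already fallen during that interval and dawn holds some target too. Mean values give 0.460. The peak share of target, the ratio raised to the power ratio/(1 − ratio), goes from 49.9% to 51.6%. The midnight run, read separately, gives 50.4% of its starting material at 35 min, its top reading.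

With the ratio near a half, a partner spend b, as a share of the charge, gives target share b(1 − b/2), and the peak costs b = 1. The spring run holds partner at 52.5% of its starting material, so partner is the limiting reagent, and the rule reckons 38.7% target in spring for its whole partner charge spent.

The pace comes from dawn's first interval. Scaled to spring at its full partner charge, the logarithmic clock of starting material reaches 0.423 by 53 min, so b is 38.1% and target 30.8%. But partner falls on the way. Its mean under that spend gives b of 25.2% and target 22.0%, which overcorrects, and the next pass gives 29.7% and 25.3%. This reckoning commits to 23.6%.

The forecast, made separately, gives 1.03 and 1 for the orders, 24.5% for spring, and the product reacts on with the second partner, adding “Simple decay or binding fits less well.”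

The flask gives 1.0 and 1.2, 23.1%, and the product reacts on with the second partner.

    starting material + partner → target (0.03558 L mol⁻¹ min⁻¹)
    starting material + 2 partner → target + partner (0.01074 L² mol⁻² min⁻¹)
    target + partner → side product (0.02154 L mol⁻¹ min⁻¹)

At the dawn charge of partner, the route to target through 2 partner ran at 19.3% of the rate of the first route, with the partner order at 1.2 against the forecast's 1. In the spring run, both routes formed target for 53 min while partner also consumed the target present, and at 23.1% target the rule, with the ratio as read at the dawn partner charge, estimates starting material at 75.1% of its charge and the loss at 15.5% of formation.

The readings are calculated from invented constants; noise was put on by code.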